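**Plan**
Retrosynthesis: the furan-2(5H)-one is opened at C2–C3 and O1–C5. This removes CO2 (O1–C2=O) and leaves a trimethylenemethane-type unit, because ring carbon C4 carries three carbon arms (C3, C5 and the first side-chain CH2). The unit is carried as an allylsilane (future C3) with a phenylsulfonyl leaving group on the side-chain carbon.
Further cuts: the CH2–CH(SO2Ph) bond to a geraniol-derived C11 chain (sulfone alkylation), the ring–CH2CH2 bond (B-alkyl Suzuki–Miyaura coupling with 2-iodocyclohex-2-enone), and the two ring C–CH3 bonds at C5 and C4 of the cyclohexenone.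
Forward: geraniol → silyl-protected C11 triene → union with the six-membered ring → conjugate methylation and enolate methylation → desaturation and MeLi addition → chain-end sulfone coupling → sequenced formal (3+2) annulation with CO2 to the butenolide → oxidative 1,3-transposition to the 3-methylcyclohexenone.
Stereochemistry: C5 (R) from a ligand-controlled copper-catalysed conjugate addition; C4 (R) from methylation of the derived enolate anti to the C5 methyl; both E-alkenes come from geraniol, the second one fixed by E-selective SeO2 oxidation.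

Key step: step 14

Assumption: the target is the (4R,5R) enantiomer as drawn, with the C4 and C5 ring methyl groups trans and the side chain cis to the C5 methyl (TBS = tert-butyldimethylsilyl).

Step 1
Reactants: 1 geraniol
Product: 2 geranyl TBS ether
Conditions: TBSCl, imidazole, DMF, rt
Reagents that add atoms: tert-butyldimethylsilyl chloride CC(C)(C)[Si](C)(C)Cl
Why: Standard silylation of the primary allylic alcohol; the TBS ether should withstand every step up to the fluoride deprotection.

Step 2
Reactants: 2 geranyl TBS ether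
Product: 3 (2E,6E)-8-(TBSO)-2,6-dimethylocta-2,6-dien-1-ol
Conditions: SeO2 (cat.), t-BuOOH, salicylic acid (cat.), CH2Cl2, rt
Reagents that add atoms: tert-butyl hydroperoxide CC(C)(C)OO
Why: SeO2-catalysed allylic oxidation (ene reaction, then [2,3]-sigmatropic shift) attacks the more electron-rich terminal trisubstituted alkene and oxidises its (E)-methyl group, which fixes the E geometry of the second chain alkene.

Step 3
Reactants: 3 allylic alcohol
Product: 4 (2E,6E)-8-(TBSO)-2,6-dimethylocta-2,6-dienal
Conditions: MnO2, CH2Cl2, rt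
Reagents that add atoms: none
Why: MnO2 oxidises the allylic alcohol chemoselectively to the (E)-enal without touching the alkenes or the silyl ether.

Step 4
Reactants: 4 enal
Product: 5 tert-butyl{[(2E,6E)-3,7-dimethylnona-2,6,8-trien-1-yl]oxy}dimethylsilane
Conditions: Ph3PCH3Br, n-BuLi, THF, 0 °C → rt
Reagents that add atoms: methyltriphenylphosphonium bromide C[P+](c1ccccc1)(c1ccccc1)c1ccccc1.[Br-]
Why: Wittig methylenation of the enal gives the terminal 1,3-diene without disturbing the existing E-alkenes.

Step 5
Reactants: 6 cyclohex-2-en-1-one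
Product: 7 2-iodocyclohex-2-en-1-one
Conditions: I2, pyridine, CH2Cl2, 0 °C → rt
Reagents that add atoms: iodine [I][I]
Why: Pyridine-mediated α-iodination of the enone (conjugate addition of pyridine, iodination of the enolate, elimination) gives the sp2 coupling partner.

Step 6
Reactants: 5 triene; 7 2-iodocyclohex-2-en-1-one
Product: 9 2-[(3E,7E)-9-(TBSO)-3,7-dimethylnona-3,7-dien-1-yl]cyclohex-2-en-1-one, via B-alkyl-9-BBN adduct 8 (not isolated)
Conditions: 9-BBN, THF, 0 °C → rt; then 7, PdCl2(dppf) (cat., divalent palladium), Ph3As, Cs2CO3, DMF/H2O, rt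
Reagents that add atoms: none
Why: B-alkyl Suzuki–Miyaura coupling: 9-BBN should add anti-Markovnikov only to the monosubstituted terminus of the diene (the trisubstituted alkenes are inert), and the homoallylic borane then couples with the α-iodoenone.

Step 7
Reactants: 9 2-alkylcyclohexenone
Product: 12 (2R,3R)-2-[(3E,7E)-9-(TBSO)-3,7-dimethylnona-3,7-dien-1-yl]-2,3-dimethylcyclohexan-1-one, via dimethylaluminium enolate 10 (not isolated), via lithium aluminate enolate 11 (not isolated)
Conditions: Me3Al, copper thiophene-2-carboxylate CuTC (cat., monovalent copper), BINOL-derived bis(1-phenylethyl)amine phosphoramidite (cat., enantiomer directing methyl to the Re face of C3), Et2O, −30 °C; then MeLi, THF/DMPU, MeI, −30 → 0 °C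
Reagents that add atoms: trimethylaluminium C[Al](C)C; iodomethane IC
Why: Copper-catalysed asymmetric conjugate addition of Me3Al to the α-substituted cyclohexenone sets C3 (R) under ligand control, and the aluminate enolate (activated by MeLi) is C-methylated by MeI on the face anti to the pseudoaxial C3 methyl, which makes the quaternary C2 (R) with the two ring methyls trans.

Step 8
Reactants: 12 ketone
Product: 14 (5R,6R)-6-[(3E,7E)-9-(TBSO)-3,7-dimethylnona-3,7-dien-1-yl]-5,6-dimethylcyclohex-2-en-1-one, via trimethylsilyl enol ether 13 (not isolated)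
Conditions: LDA, TMSCl, THF, −78 °C; then Pd(OAc)2 (1 equiv, divalent palladium), MeCN, rt
Reagents that add atoms: none
Why: Saegusa–Ito oxidation: the ketone can enolise only away from the quaternary carbon, so silyl enol ether formation and dehydrosilylation place the new C=C regiospecifically.

Step 9
Reactants: 14 enone
Product: 15 (5R,6R)-6-[(3E,7E)-9-(TBSO)-3,7-dimethylnona-3,7-dien-1-yl]-1,5,6-trimethylcyclohex-2-en-1-ol (both C1 epimers)
Conditions: MeLi, Et2O, −78 °C
Reagents that add atoms: methyllithium [Li]C
Why: 1,2-Addition of methyllithium to the enone gives the tertiary allylic alcohol; both C1 epimers are acceptable because this centre becomes sp2 in step 15.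

Step 10
Reactants: 15 silyl ether
Product: 16 (5R,6R)-6-[(3E,7E)-9-hydroxy-3,7-dimethylnona-3,7-dien-1-yl]-1,5,6-trimethylcyclohex-2-en-1-ol
Conditions: TBAF, THF, 0 °C
Reagents that add atoms: none
Why: Fluoride cleaves the silyl ether without affecting the tertiary allylic alcohol.

Step 11
Reactants: 16 diol
Product: 18 (5R,6R)-6-[(3E,7E)-9-bromo-3,7-dimethylnona-3,7-dien-1-yl]-1,5,6-trimethylcyclohex-2-en-1-ol, via primary allylic mesylate 17 (not isolated)
Conditions: MsCl, Et3N, THF, −40 °C; then LiBr, −40 → 0 °C
Reagents that add atoms: lithium bromide [Li+].[Br-]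
Why: The unhindered primary allylic alcohol is mesylated selectively (the hindered tertiary alcohol is not) and bromide displaces the allylic mesylate in an SN2 reaction.

Step 12
Reactants: 19 [2-(chloromethyl)prop-2-en-1-yl]trimethylsilane
Product: 20 trimethyl{2-[(phenylsulfonyl)methyl]prop-2-en-1-yl}silane
Conditions: PhSO2Na, DMF, rt
Reagents that add atoms: sodium benzenesulfinate [Na+].[O-]S(=O)c1ccccc1
Why: S-Alkylation of the sulfinate by the allylic chloride (SN2) gives a reagent that combines an α-sulfonyl CH2 (carbanion precursor and later leaving group) with an allylsilane (latent nucleophile for CO2).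

Step 13
Reactants: 20 silyl sulfone; 18 allylic bromide
Product: 22 (5R,6R)-6-[(3E,7E)-3,7-dimethyl-11-methylidene-10-(phenylsulfonyl)-12-(trimethylsilyl)dodeca-3,7-dien-1-yl]-1,5,6-trimethylcyclohex-2-en-1-ol (epimers at the sulfone carbon), via α-lithiated sulfone 21 (not isolated)
Conditions: n-BuLi (on 20, 2.2 equiv), THF, −78 °C; then 18, −78 → −20 °C
Reagents that add atoms: none
Why: Alkylation of the α-sulfonyl allyl carbanion at the sulfone-bearing carbon by the primary allylic bromide (SN2) joins the chain to the four-carbon unit; the new sulfone stereocentre forms as a mixture that is erased in step 14, and the excess of 21 also deprotonates the tertiary hydroxyl.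

Step 14
Reactants: 22 allylsilane sulfone
Product: 25 4-{(3E,7E)-10-[(1R,6R)-2-hydroxy-1,2,6-trimethylcyclohex-3-en-1-yl]-4,8-dimethyldeca-3,7-dien-1-yl}furan-2(5H)-one, via caesium carboxylate 23 (not isolated), via exocyclic alkylidene lactone 24 (not isolated)
Conditions: CsF, CO2 (1 atm), DMF, rt → 50 °C; argon purge; then Pd(PPh3)4 (cat., zerovalent palladium), DBU (cat.), 60 °C
Reagents that add atoms: carbon dioxide O=C=O
Why: Proposed new method: fluoride attacks silicon of the allylsilane and the resulting 2-substituted allyl nucleophile, whose two termini are both CH2 groups, is carboxylated by CO2 (first new bond, C2–C3 of the future furanone) before any palladium is present, so no equilibrating trimethylenemethane–palladium species can move the site of C–C bond formation; zerovalent palladium then ionises the allylic sulfone of 23 to an η3-allyl complex, the tethered carboxylate oxygen closes on its unsubstituted CH2 terminus (second new bond, O1–C5), and base moves the exocyclic C=C of 24 into conjugation. The closest known reaction types are the palladium-catalysed (3+2) cycloaddition of CO2 with trimethylenemethane generated from 2-(silylmethyl)allyl esters, fluoride-triggered desilylative carboxylation of benzylic and alkynyl silanes, and palladium-catalysed substitution of allylic sulfones. The lactone ring closes by O-allylation at the terminal carbon of the η3-allyl unit, formally a 5-exo-tet closure with palladium as the nucleofuge outside the ring. No stereocentre is created: the sulfone-bearing carbon (epimer mixture) and the E/Z geometry of 24 are both erased, so all isomers should converge on one butenolide. The step needs regioselectivity in both bond formations and chemoselectivity against three other alkenes and a tertiary allylic alcohol; the first is secured by running carboxylation before ionisation and by the preference of carboxylate for the less hindered allyl terminus, with reversible ionisation draining into the conjugated product, and the second by the absence of any electrophilic oxidant and by purging CO2 before palladium is added, so that the tertiary alcohol is not activated as a carbonate.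

Step 15
Reactants: 25 butenolide tertiary allylic alcohol
Product: 26 cyclolinteinone
Conditions: pyridinium chlorochromate (C5H5NH)[CrO3Cl], 4 Å molecular sieves, CH2Cl2, rt
Reagents that add atoms: pyridinium chlorochromate [O-][Cr](=O)(=O)Cl.c1cc[nH+]cc1
Why: Babler–Dauben oxidative transposition: the tertiary allylic chromate ester undergoes a [3,3]-sigmatropic shift and the resulting secondary allylic chromate is oxidised to the 3-methylcyclohexenone, both C1 epimers converging on the target while the butenolide and the trisubstituted alkenes should be inert to hexavalent chromium under these conditions.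

**Compound list**
1 | geraniol, (2E)-3,7-dimethylocta-2,6-dien-1-ol | CC(C)=CCC/C(C)=C/CO | starting material
2 | tert-butyl{[(2E)-3,7-dimethylocta-2,6-dien-1-yl]oxy}dimethylsilane | CC(C)=CCC/C(C)=C/CO[Si](C)(C)C(C)(C)C | intermediate
3 | (2E,6E)-8-[(tert-butyldimethylsilyl)oxy]-2,6-dimethylocta-2,6-dien-1-ol | OC/C(C)=C/CC/C(C)=C/CO[Si](C)(C)C(C)(C)C | intermediate
4 | (2E,6E)-8-[(tert-butyldimethylsilyl)oxy]-2,6-dimethylocta-2,6-dienal | O=C/C(C)=C/CC/C(C)=C/CO[Si](C)(C)C(C)(C)C | intermediate
5 | tert-butyl{[(2E,6E)-3,7-dimethylnona-2,6,8-trien-1-yl]oxy}dimethylsilane | C=C/C(C)=C/CC/C(C)=C/CO[Si](C)(C)C(C)(C)C | intermediate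
6 | cyclohex-2-en-1-one | O=C1C=CCCC1 | starting material
7 | 2-iodocyclohex-2-en-1-one | IC1=CCCCC1=O | intermediate
8 | 9-[(3E,7E)-9-(TBSO)-3,7-dimethylnona-3,7-dien-1-yl]-9-borabicyclo[3.3.1]nonane | B1(CC/C(C)=C/CC/C(C)=C/CO[Si](C)(C)C(C)(C)C)C2CCCC1CCC2 | intermediate
9 | 2-[(3E,7E)-9-(TBSO)-3,7-dimethylnona-3,7-dien-1-yl]cyclohex-2-en-1-one | O=C1CCCC=C1CC/C(C)=C/CC/C(C)=C/CO[Si](C)(C)C(C)(C)C | intermediate
10 | dimethylaluminium enolate of (3R)-2-alkyl-3-methylcyclohexanone (O–AlMe2 on C1, C1=C2) | C[Al](C)OC1=C(CC/C(C)=C/CC/C(C)=C/CO[Si](C)(C)C(C)(C)C)[C@H](C)CCC1 | intermediate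
11 | lithium trimethyl(enolato)aluminate of the same (3R) enolate | [Li+].C[Al-](C)(C)OC1=C(CC/C(C)=C/CC/C(C)=C/CO[Si](C)(C)C(C)(C)C)[C@H](C)CCC1 | intermediate
12 | (2R,3R)-2-[(3E,7E)-9-(TBSO)-3,7-dimethylnona-3,7-dien-1-yl]-2,3-dimethylcyclohexan-1-one | O=C1CCC[C@@H](C)[C@@]1(C)CC/C(C)=C/CC/C(C)=C/CO[Si](C)(C)C(C)(C)C | intermediate
13 | {[(5R,6R)-6-[(3E,7E)-9-(TBSO)-3,7-dimethylnona-3,7-dien-1-yl]-5,6-dimethylcyclohex-1-en-1-yl]oxy}trimethylsilane | C[Si](C)(C)OC1=CCC[C@@H](C)[C@@]1(C)CC/C(C)=C/CC/C(C)=C/CO[Si](C)(C)C(C)(C)C | intermediate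
14 | (5R,6R)-6-[(3E,7E)-9-(TBSO)-3,7-dimethylnona-3,7-dien-1-yl]-5,6-dimethylcyclohex-2-en-1-one | O=C1C=CC[C@@H](C)[C@@]1(C)CC/C(C)=C/CC/C(C)=C/CO[Si](C)(C)C(C)(C)C | intermediate
15 | (5R,6R)-6-[(3E,7E)-9-(TBSO)-3,7-dimethylnona-3,7-dien-1-yl]-1,5,6-trimethylcyclohex-2-en-1-ol (C1 epimers) | CC1(O)C=CC[C@@H](C)[C@@]1(C)CC/C(C)=C/CC/C(C)=C/CO[Si](C)(C)C(C)(C)C | intermediate
16 | (5R,6R)-6-[(3E,7E)-9-hydroxy-3,7-dimethylnona-3,7-dien-1-yl]-1,5,6-trimethylcyclohex-2-en-1-ol | CC1(O)C=CC[C@@H](C)[C@@]1(C)CC/C(C)=C/CC/C(C)=C/CO | intermediate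
17 | primary allylic methanesulfonate of 16 | CC1(O)C=CC[C@@H](C)[C@@]1(C)CC/C(C)=C/CC/C(C)=C/COS(C)(=O)=O | intermediate
18 | (5R,6R)-6-[(3E,7E)-9-bromo-3,7-dimethylnona-3,7-dien-1-yl]-1,5,6-trimethylcyclohex-2-en-1-ol | CC1(O)C=CC[C@@H](C)[C@@]1(C)CC/C(C)=C/CC/C(C)=C/CBr | intermediate
19 | [2-(chloromethyl)prop-2-en-1-yl]trimethylsilane | C[Si](C)(C)CC(=C)CCl | starting material
20 | trimethyl{2-[(phenylsulfonyl)methyl]prop-2-en-1-yl}silane | C[Si](C)(C)CC(=C)CS(=O)(=O)c1ccccc1 | intermediate
21 | α-lithio derivative of 20 (lithium on the sulfone-bearing carbon) | [Li]C(C(=C)C[Si](C)(C)C)S(=O)(=O)c1ccccc1 | intermediate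
22 | (5R,6R)-6-[(3E,7E)-3,7-dimethyl-11-methylidene-10-(phenylsulfonyl)-12-(trimethylsilyl)dodeca-3,7-dien-1-yl]-1,5,6-trimethylcyclohex-2-en-1-ol (epimers at C1 and at the sulfone carbon) | CC1(O)C=CC[C@@H](C)[C@@]1(C)CC/C(C)=C/CC/C(C)=C/CC(C(=C)C[Si](C)(C)C)S(=O)(=O)c1ccccc1 | intermediate
23 | caesium (6E,10E)-13-[(1R,6R)-2-hydroxy-1,2,6-trimethylcyclohex-3-en-1-yl]-7,11-dimethyl-3-methylidene-4-(phenylsulfonyl)trideca-6,10-dienoate | [Cs+].CC1(O)C=CC[C@@H](C)[C@@]1(C)CC/C(C)=C/CC/C(C)=C/CC(C(=C)CC(=O)[O-])S(=O)(=O)c1ccccc1 | intermediate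
24 | 4-{(3E,7E)-10-[(1R,6R)-2-hydroxy-1,2,6-trimethylcyclohex-3-en-1-yl]-4,8-dimethyldeca-3,7-dien-1-ylidene}dihydrofuran-2(3H)-one (E/Z mixture at the exocyclic alkene) | CC1(O)C=CC[C@@H](C)[C@@]1(C)CC/C(C)=C/CC/C(C)=C/CC=C1CC(=O)OC1 | intermediate
25 | 4-{(3E,7E)-10-[(1R,6R)-2-hydroxy-1,2,6-trimethylcyclohex-3-en-1-yl]-4,8-dimethyldeca-3,7-dien-1-yl}furan-2(5H)-one | CC1(O)C=CC[C@@H](C)[C@@]1(C)CC/C(C)=C/CC/C(C)=C/CCC1=CC(=O)OC1 | intermediate
26 | cyclolinteinone, 4-{(3E,7E)-4,8-dimethyl-10-[(1R,6R)-1,2,6-trimethyl-4-oxocyclohex-2-en-1-yl]deca-3,7-dien-1-yl}furan-2(5H)-one | CC1=CC(=O)C[C@@H](C)[C@@]1(C)CC/C(C)=C/CC/C(C)=C/CCC1=CC(=O)OC1 | target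

**Step count**
Total: 15 steps. Longest linear sequence: 13 steps (geraniol 1 to 26 through steps 1–4, 6–11 and 13–15; steps 5 and 12 are side branches).

**Three steps most likely to fail**

Step 14 (bears the label "Proposed new method:"). The fluoride-triggered carboxylation may be outrun by protodesilylation of the allylsilane. In the palladium stage, sulfinate return or closure at the substituted allyl terminus may compete with O-allylation at the CH2 terminus. The fallback uses known chemistry and sets out from bromide 18. Alkylation of dilithiated 2-methylprop-2-en-1-ol (n-BuLi, TMEDA, Et2O) with 18 should give the 2-methylidene primary allylic alcohol F1. Selective acylation of its primary hydroxyl with acryloyl chloride and Et3N gives the acrylate F2. Ring-closing metathesis with the second-generation Grubbs catalyst RuCl2(H2IMes)(PCy3)(=CHPh) in CH2Cl2 at reflux closes the furanone by forming its C3=C4 bond, and the route is rejoined at 25.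

Step 7. C-Methylation of the congested aluminate enolate may be sluggish or unselective (O-methylation, proton exchange, erosion of the anti facial selectivity). The fallback sets out from enone 9. The same copper-catalysed methyl transfer, quenched with TMSOTf, gives the trimethylsilyl enol ether F3. Simmons–Smith cyclopropanation (Et2Zn, CH2I2, CH2Cl2, 0 °C) should occur on the face anti to the C3 methyl and faster at the electron-rich enol ether than at the trisubstituted chain alkenes, giving the siloxycyclopropane F4. NaOH in MeOH opens the three-membered ring at the oxygen-bearing carbon and unveils the quaternary α-methyl ketone, rejoining the route at 12.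

Step 6. Regiocontrol may be lost in the monohydroboration of the conjugated diene (attack at the internal position, or double hydroboration). The fallback sets out from allylic alcohol 3. Acetylation (Ac2O, pyridine) gives the allylic acetate F5. Miyaura borylation (B2pin2, Pd2(dba)3 as zerovalent palladium source, DMSO) gives the linear (E)-allyl pinacol boronate F6. Matteson homologation with ClCH2Li (from BrCH2Cl and n-BuLi, −78 °C) inserts one CH2 between boron and the allylic carbon and gives the homoallylic pinacol boronate F7. Suzuki–Miyaura coupling of F7 with iodoenone 7 (Pd(OAc)2, SPhos, K3PO4, toluene/H2O) rejoins the route at 9.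

Further compounds
F1 | step 14 | (5R,6R)-6-[(3E,7E)-11-(hydroxymethyl)-3,7-dimethyldodeca-3,7,11-trien-1-yl]-1,5,6-trimethylcyclohex-2-en-1-ol | CC1(O)C=CC[C@@H](C)[C@@]1(C)CC/C(C)=C/CC/C(C)=C/CCC(=C)CO
F2 | step 14 | prop-2-enoate (acrylate) ester of the primary hydroxyl of F1 | CC1(O)C=CC[C@@H](C)[C@@]1(C)CC/C(C)=C/CC/C(C)=C/CCC(=C)COC(=O)C=C
F3 | step 7 | {[(3R)-2-[(3E,7E)-9-(TBSO)-3,7-dimethylnona-3,7-dien-1-yl]-3-methylcyclohex-1-en-1-yl]oxy}trimethylsilane | C[Si](C)(C)OC1=C(CC/C(C)=C/CC/C(C)=C/CO[Si](C)(C)C(C)(C)C)[C@H](C)CCC1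
F4 | step 7 | 1-(trimethylsilyloxy)-6-[(3E,7E)-9-(TBSO)-3,7-dimethylnona-3,7-dien-1-yl]-5-methylbicyclo[4.1.0]heptane, cyclopropane CH2 anti to the 5-methyl | C[Si](C)(C)O[C@@]12CCC[C@@H](C)[C@@]1(C2)CC/C(C)=C/CC/C(C)=C/CO[Si](C)(C)C(C)(C)C
F5 | step 6 | (2E,6E)-8-(TBSO)-2,6-dimethylocta-2,6-dien-1-yl acetate | CC(=O)OC/C(C)=C/CC/C(C)=C/CO[Si](C)(C)C(C)(C)C
F6 | step 6 | 2-[(2E,6E)-8-(TBSO)-2,6-dimethylocta-2,6-dien-1-yl]-4,4,5,5-tetramethyl-1,3,2-dioxaborolane | CC1(C)OB(C/C(C)=C/CC/C(C)=C/CO[Si](C)(C)C(C)(C)C)OC1(C)C
F7 | step 6 | 2-[(3E,7E)-9-(TBSO)-3,7-dimethylnona-3,7-dien-1-yl]-4,4,5,5-tetramethyl-1,3,2-dioxaborolane | CC1(C)OB(CC/C(C)=C/CC/C(C)=C/CO[Si](C)(C)C(C)(C)C)OC1(C)C
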